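The oxane (ring B; O1, C2 carrying the 2-arylethyl chain, C4–OH, C6–aryl) is cut at C5–C6. C6 is bonded to O1 and to the electron-rich syringyl ring C, so in an open-chain benzyl ether its C–H can leave as hydride to DDQ. The oxocarbenium ion so formed is trapped by a C4 enol acetate: one operation makes C5–C6, closes ring B as the 4-ketone and places the C6 aryl cis to the C2 chain. The precursor is the O-benzylsyringyl ether of an (S)-homopropargylic alcohol, converted to its 2-acetoxyalkene, with the guaiacyl phenol (ring A) held as an electron-poor pivalate.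

Key step: step 10

Remark: with the numbering above the target is (2S,4R,6S), i.e. all three ring substituents cis (all equatorial). No correction to the precursor and product skeletons was found necessary. The only design change is at the end, where ketone reduction and pivalate removal are run in one flask.

Assumption: the (R)-configured binaphthyl phosphoric acid is taken to direct the allenylboronate to the Re face of aldehyde 5, as this catalyst class does with other aldehydes; the sense would be checked on alcohol 8 by Mosher ester analysis and the (S)-catalyst used if it proved opposite.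

Step 1
Reactants: 1 eugenol
Product: 2 4-allyl-2-methoxyphenyl pivalate
Conditions: pivaloyl chloride, Et3N, 4-(dimethylamino)pyridine (cat.), CH2Cl2, 0 °C → rt
Reagents that add atoms: pivaloyl chloride, CC(C)(C)C(Cl)=O
Why: Nucleophile-catalysed O-acylation of the phenol (Schotten–Baumann-type esterification) should be clean, and the pivalate both protects ring A and makes it too electron-poor to be oxidised in step 10.

Step 2
Reactants: 2 4-allyl-2-methoxyphenyl pivalate
Product: 4 4-(3-hydroxypropyl)-2-methoxyphenyl pivalate, via alkylborane 3 (not isolated)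
Conditions: 9-borabicyclo[3.3.1]nonane (9-BBN), THF, 0 °C → rt; then NaBO3·4H2O, H2O, rt
Reagents that add atoms: sodium perborate, [Na+].[O-]OB=O (source of the hydroxyl oxygen); 9-borabicyclo[3.3.1]nonane, B1C2CCCC1CCC2 (its atoms stay only in intermediate 3)
Why: Brown hydroboration–oxidation, in which the bulky borane adds anti-Markovnikov to the terminal alkene and the mildly basic perborate oxidises the C–B bond without cleaving the hindered aryl pivalate.

Step 3
Reactants: 4 4-(3-hydroxypropyl)-2-methoxyphenyl pivalate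
Product: 5 2-methoxy-4-(3-oxopropyl)phenyl pivalate
Conditions: 2,2,6,6-tetramethylpiperidin-1-oxyl (TEMPO, 10 mol %), PhI(OAc)2 (1.1 equiv), CH2Cl2, rt
Reagents that add atoms: none
Why: Oxoammonium-catalysed alcohol oxidation with PhI(OAc)2 as terminal oxidant should stop at the aldehyde and leave the ester and the deactivated arene untouched.

Step 4
Reactants: 5 2-methoxy-4-(3-oxopropyl)phenyl pivalate; 6 allenylboronic acid pinacol ester
Product: 8 4-[(3S)-3-hydroxyhex-5-yn-1-yl]-2-methoxyphenyl pivalate, via pinacol borate ester 7 (not isolated)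
Conditions: (R)-3,3′-bis(2,4,6-triisopropylphenyl)-1,1′-binaphthyl-2,2′-diyl hydrogen phosphate (10 mol %), 4 Å molecular sieves, toluene, −20 °C; aq. NaHCO3 work-up
Reagents that add atoms: none
Why: Chiral Brønsted acid-catalysed propargylboration, in which the phosphoric acid hydrogen-bonds to a boronate oxygen and the formyl hydrogen so that the allenylboronate adds through a closed six-membered (SE2′) transition state to the Re face, setting the future C2 as (S), and work-up hydrolyses borate 7.

Step 5
Reactants: 9 syringaldehyde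
Product: 10 4-(benzyloxy)-3,5-dimethoxybenzaldehyde
Conditions: benzyl bromide, K2CO3, DMF, 60 °C
Reagents that add atoms: benzyl bromide, BrCc1ccccc1
Why: Williamson ether synthesis on the phenoxide, to which the aldehyde is inert.

Step 6
Reactants: 10 4-(benzyloxy)-3,5-dimethoxybenzaldehyde
Product: 11 [4-(benzyloxy)-3,5-dimethoxyphenyl]methanol
Conditions: NaBH4, MeOH–THF, 0 °C
Reagents that add atoms: none
Why: Borohydride reduction of an aryl aldehyde to the benzylic alcohol is chemoselective and leaves the benzyl ether alone.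

Step 7
Reactants: 11 [4-(benzyloxy)-3,5-dimethoxyphenyl]methanol
Product: 12 4-(benzyloxy)-3,5-dimethoxybenzyl 2,2,2-trichloroacetimidate
Conditions: Cl3CCN, 1,8-diazabicyclo[5.4.0]undec-7-ene (DBU, cat.), CH2Cl2, 0 °C
Reagents that add atoms: trichloroacetonitrile, ClC(Cl)(Cl)C#N
Why: Base-catalysed addition of the alkoxide to the nitrile (trichloroacetimidate formation) is the standard activation of an electron-rich benzyl alcohol for acid-catalysed O-alkylation.

Step 8
Reactants: 8 4-[(3S)-3-hydroxyhex-5-yn-1-yl]-2-methoxyphenyl pivalate; 12 4-(benzyloxy)-3,5-dimethoxybenzyl 2,2,2-trichloroacetimidate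
Product: 13 4-[(3S)-3-{[4-(benzyloxy)-3,5-dimethoxybenzyl]oxy}hex-5-yn-1-yl]-2-methoxyphenyl pivalate
Conditions: CF3SO3H (1–2 mol %), CH2Cl2, −20 → 0 °C, imidate 12 added slowly (1.5 equiv)
Reagents that add atoms: none
Why: Acid-catalysed benzylation with a trichloroacetimidate, in which protonation at nitrogen releases trichloroacetamide and a stabilised trialkoxybenzyl cation that the secondary alcohol captures, under conditions that spare the base-labile aryl pivalate and do not break the C–O bond at the stereocentre.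

Step 9
Reactants: 13 4-[(3S)-3-{[4-(benzyloxy)-3,5-dimethoxybenzyl]oxy}hex-5-yn-1-yl]-2-methoxyphenyl pivalate
Product: 14 (4S)-4-{[4-(benzyloxy)-3,5-dimethoxybenzyl]oxy}-6-[3-methoxy-4-(pivaloyloxy)phenyl]hex-1-en-2-yl acetate
Conditions: [RuCl2(p-cymene)]2 (2 mol %), tri(2-furyl)phosphine (4 mol %), Na2CO3 (15 mol %), AcOH (2 equiv), toluene, 80 °C
Reagents that add atoms: acetic acid, CC(=O)O
Why: Ruthenium-catalysed Markovnikov hydroacyloxylation of a terminal alkyne (acetate attack at the internal carbon of the metal-bound alkyne, then protodemetalation) gives the 2-acetoxy-1-alkene in a buffered medium that should leave the benzylic ether and both esters intact.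

Step 10
Reactants: 14 (4S)-4-{[4-(benzyloxy)-3,5-dimethoxybenzyl]oxy}-6-[3-methoxy-4-(pivaloyloxy)phenyl]hex-1-en-2-yl acetate
Product: 17 4-{2-[(2S,6S)-6-[4-(benzyloxy)-3,5-dimethoxyphenyl]-4-oxooxan-2-yl]ethyl}-2-methoxyphenyl pivalate, via oxocarbenium ion 15 (not isolated), via acetyl oxocarbenium ion 16 (not isolated)
Conditions: 2,3-dichloro-5,6-dicyano-1,4-benzoquinone (DDQ, 2 equiv), 2,6-dichloropyridine (4 equiv), 4 Å molecular sieves, ClCH2CH2Cl, rt → 45 °C
Reagents that add atoms: none
Why: DDQ takes an electron from the trialkoxyarene and then a hydrogen atom from the ring-bound O–CH2 group (net hydride loss) to give the (E)-aryl oxocarbenium ion 15, whose C6 is attacked by the terminal carbon of the enol acetate to form C5–C6 and ion 16, which hands its acetyl group to the hydroquinone anion and leaves ketone 17. The closest known reaction type is the DDQ-mediated oxidative C–H cleavage of electron-rich benzylic ethers with Prins-type capture by a tethered enol acetate to give cis-2,6-disubstituted oxan-4-ones. Ring B closes in a 6-endo-trig mode through a chair transition state. The new stereocentre C6 is controlled by C2: with the (E)-oxocarbenium geometry the aryl group and the C2 chain both sit equatorial in the chair, so C6 forms cis to C2, i.e. (6S). Site selectivity among three benzylic positions is required and is secured by the substrate: only the syringyl CH2 is both oxygen-bound and aligned with the π-system of an oxidisable ring, ring A and its ArCH2 are deactivated by the pivalate, and the PhCH2O group sits on an oxygen twisted out of conjugation by the two flanking methoxy groups and carries an electron-poor phenyl ring. 2,6-Dichloropyridine buffers adventitious acid and the sieves keep water from hydrolysing 15, and gentle warming is foreseen because the trialkoxy ring is a weaker donor than a p-anisyl ring.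

Step 11
Reactants: 17 4-{2-[(2S,6S)-6-[4-(benzyloxy)-3,5-dimethoxyphenyl]-4-oxooxan-2-yl]ethyl}-2-methoxyphenyl pivalate
Product: 19 4-{2-[(2S,4R,6S)-6-[4-(benzyloxy)-3,5-dimethoxyphenyl]-4-hydroxyoxan-2-yl]ethyl}-2-methoxyphenol, via pivalate alcohol 18 (not isolated)
Conditions: NaBH4, MeOH–THF, −20 °C; then K2CO3 (2 equiv), MeOH, rt, same flask; aq. NH4Cl work-up
Reagents that add atoms: none
Why: Small-hydride reduction of the conformationally locked oxan-4-one proceeds by axial attack to give the equatorial (4R) alcohol cis to the C2 and C6 substituents, and base-mediated transesterification (methanolysis) then removes the aryl pivalate without touching any stereocentre.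

Step 12
Reactants: 19 4-{2-[(2S,4R,6S)-6-[4-(benzyloxy)-3,5-dimethoxyphenyl]-4-hydroxyoxan-2-yl]ethyl}-2-methoxyphenol
Product: 20 4-[(2S,4R,6S)-4-hydroxy-6-[2-(4-hydroxy-3-methoxyphenyl)ethyl]oxan-2-yl]-2,6-dimethoxyphenol (target CNP0302691.1)
Conditions: H2 (1 atm), 10% Pd/C, EtOAc, rt, stopped at full conversion
Reagents that add atoms: none
Why: Catalytic hydrogenolysis of the aryl benzyl ether should be much faster, in a neutral solvent at 1 atm, than cleavage of the cyclic benzylic C6–O1 bond, and it changes no stereocentre.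

Compound list
1 | eugenol | C=CCc1ccc(O)c(OC)c1 | starting material
2 | 4-allyl-2-methoxyphenyl pivalate | C=CCc1ccc(OC(=O)C(C)(C)C)c(OC)c1 | intermediate
3 | B-alkyl-9-borabicyclo[3.3.1]nonane adduct of 2 (not isolated) | COc1cc(CCCB2C3CCCC2CCC3)ccc1OC(=O)C(C)(C)C | intermediate
4 | 4-(3-hydroxypropyl)-2-methoxyphenyl pivalate | COc1cc(CCCO)ccc1OC(=O)C(C)(C)C | intermediate
5 | 2-methoxy-4-(3-oxopropyl)phenyl pivalate | COc1cc(CCC=O)ccc1OC(=O)C(C)(C)C | intermediate
6 | allenylboronic acid pinacol ester | C=C=CB1OC(C)(C)C(C)(C)O1 | starting material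
7 | pinacol borate ester of (S)-alcohol 8 (not isolated) | COc1cc(CC[C@H](OB2OC(C)(C)C(C)(C)O2)CC#C)ccc1OC(=O)C(C)(C)C | intermediate
8 | 4-[(3S)-3-hydroxyhex-5-yn-1-yl]-2-methoxyphenyl pivalate | COc1cc(CC[C@H](O)CC#C)ccc1OC(=O)C(C)(C)C | intermediate
9 | syringaldehyde | COc1cc(C=O)cc(OC)c1O | starting material
10 | 4-(benzyloxy)-3,5-dimethoxybenzaldehyde | COc1cc(C=O)cc(OC)c1OCc1ccccc1 | intermediate
11 | [4-(benzyloxy)-3,5-dimethoxyphenyl]methanol | COc1cc(CO)cc(OC)c1OCc1ccccc1 | intermediate
12 | 4-(benzyloxy)-3,5-dimethoxybenzyl 2,2,2-trichloroacetimidate | COc1cc(COC(=N)C(Cl)(Cl)Cl)cc(OC)c1OCc1ccccc1 | intermediate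
13 | 4-[(3S)-3-{[4-(benzyloxy)-3,5-dimethoxybenzyl]oxy}hex-5-yn-1-yl]-2-methoxyphenyl pivalate | COc1cc(CC[C@H](OCc2cc(OC)c(OCc3ccccc3)c(OC)c2)CC#C)ccc1OC(=O)C(C)(C)C | intermediate
14 | (4S)-4-{[4-(benzyloxy)-3,5-dimethoxybenzyl]oxy}-6-[3-methoxy-4-(pivaloyloxy)phenyl]hex-1-en-2-yl acetate (key-step precursor) | COc1cc(CC[C@H](OCc2cc(OC)c(OCc3ccccc3)c(OC)c2)CC(=C)OC(C)=O)ccc1OC(=O)C(C)(C)C | intermediate
15 | (E)-aryl oxocarbenium ion from hydride loss at the syringyl CH2 of 14 (cation, not isolated) | COc1cc(CC[C@H](/[O+]=C/c2cc(OC)c(OCc3ccccc3)c(OC)c2)CC(=C)OC(C)=O)ccc1OC(=O)C(C)(C)C | intermediate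
16 | ring-closed O-acetyl oxocarbenium ion at C4 (cation, not isolated) | COc1cc(CC[C@H]2CC(=[O+]C(C)=O)C[C@@H](c3cc(OC)c(OCc4ccccc4)c(OC)c3)O2)ccc1OC(=O)C(C)(C)C | intermediate
17 | 4-{2-[(2S,6S)-6-[4-(benzyloxy)-3,5-dimethoxyphenyl]-4-oxooxan-2-yl]ethyl}-2-methoxyphenyl pivalate (key-step product) | COc1cc(CC[C@H]2CC(=O)C[C@@H](c3cc(OC)c(OCc4ccccc4)c(OC)c3)O2)ccc1OC(=O)C(C)(C)C | intermediate
18 | 4-{2-[(2S,4R,6S)-6-[4-(benzyloxy)-3,5-dimethoxyphenyl]-4-hydroxyoxan-2-yl]ethyl}-2-methoxyphenyl pivalate (not isolated) | COc1cc(CC[C@H]2C[C@@H](O)C[C@@H](c3cc(OC)c(OCc4ccccc4)c(OC)c3)O2)ccc1OC(=O)C(C)(C)C | intermediate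
19 | 4-{2-[(2S,4R,6S)-6-[4-(benzyloxy)-3,5-dimethoxyphenyl]-4-hydroxyoxan-2-yl]ethyl}-2-methoxyphenol | COc1cc(CC[C@H]2C[C@@H](O)C[C@@H](c3cc(OC)c(OCc4ccccc4)c(OC)c3)O2)ccc1O | intermediate
20 | 4-[(2S,4R,6S)-4-hydroxy-6-[2-(4-hydroxy-3-methoxyphenyl)ethyl]oxan-2-yl]-2,6-dimethoxyphenol | COc1cc(CC[C@H]2C[C@@H](O)C[C@@H](c3cc(OC)c(O)c(OC)c3)O2)ccc1O | target

Total step count: 12. Longest linear sequence: 9 steps (steps 1–4 and 8–12, from eugenol); the syringyl branch (steps 5–7) joins at step 8.

Steps most likely to fail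

1. Step 10. Hydride abstraction from the trialkoxybenzyl ether may be slow, so that hydrolysis of the oxocarbenium ion by trace water or further oxidation at the newly benzylic C6–H of the product competes with ring closure. Fallback (Prins route, sets out from 8 and 10, rejoins at 19): semi-hydrogenation of alkyne 8 (H2, Pd/CaCO3 poisoned with Pb(OAc)2, quinoline, EtOAc) should give 4-[(3S)-3-hydroxyhex-5-en-1-yl]-2-methoxyphenyl pivalate F1. Prins cyclisation of F1 with aldehyde 10 in CF3CO2H/CH2Cl2 at 0 °C → rt proceeds through the same (E)-oxocarbenium chair and equatorial capture by trifluoroacetate, and should give the all-cis (2S,4R,6S)-4-trifluoroacetoxy oxane pivalate F2. Treatment of F2 with K2CO3 in MeOH removes the trifluoroacetate and the pivalate together and delivers 19, which continues with step 12.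

2. Step 4. Facial discrimination may be insufficient with an unbranched aliphatic aldehyde, and the resulting loss of enantiopurity at C2 cannot be repaired later. Fallback (resolved-epoxide route, sets out from 5, rejoins at 8): Corey–Chaykovsky epoxidation of aldehyde 5 (trimethylsulfonium iodide, KOtBu, DMSO–THF, 0 °C) should give racemic 2-methoxy-4-[2-(oxiran-2-yl)ethyl]phenyl pivalate F3. Hydrolytic kinetic resolution of F3 with 0.55 equiv H2O uses the N,N′-bis(3,5-di-tert-butylsalicylidene)cyclohexane-1,2-diamine cobalt acetate complex (trivalent cobalt) of the configuration that consumes the (R)-oxirane, expected to be (S,S) by analogy with simple alkyloxiranes, and leaves the (S)-oxirane F4. Opening of F4 at its terminal carbon with LiC≡CSiMe3/BF3·OEt2 in THF at −78 °C gives 4-[(3S)-3-hydroxy-6-(trimethylsilyl)hex-5-yn-1-yl]-2-methoxyphenyl pivalate F5. Desilylation of F5 with Bu4NF/AcOH in THF at 0 °C returns 8.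

3. Step 8. The electron-rich benzyl cation may undergo Friedel–Crafts self-alkylation, or the imidate may rearrange to the N-benzyl trichloroacetamide, faster than the secondary alcohol captures it. Fallback (reductive etherification, sets out from 8 and 10, rejoins at 13): silylation of 8 (Me3SiCl, imidazole, CH2Cl2) gives the trimethylsilyl ether F6. Treatment of F6 with aldehyde 10, Et3SiH and BiBr3 (cat.) in MeCN at rt forms the mixed acetal-type oxocarbenium ion and reduces it in place to ether 13, without any base and without the imidate.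

Further compounds
F1 | step 10 | 4-[(3S)-3-hydroxyhex-5-en-1-yl]-2-methoxyphenyl pivalate | COc1cc(CC[C@H](O)CC=C)ccc1OC(=O)C(C)(C)C
F2 | step 10 | (2S,4R,6S)-2-[4-(benzyloxy)-3,5-dimethoxyphenyl]-6-{2-[3-methoxy-4-(pivaloyloxy)phenyl]ethyl}oxan-4-yl trifluoroacetate | COc1cc(CC[C@H]2C[C@@H](OC(=O)C(F)(F)F)C[C@@H](c3cc(OC)c(OCc4ccccc4)c(OC)c3)O2)ccc1OC(=O)C(C)(C)C
F3 | step 4 | racemic 2-methoxy-4-[2-(oxiran-2-yl)ethyl]phenyl pivalate | COc1cc(CCC2CO2)ccc1OC(=O)C(C)(C)C
F4 | step 4 | 2-methoxy-4-{2-[(2S)-oxiran-2-yl]ethyl}phenyl pivalate | COc1cc(CC[C@H]2CO2)ccc1OC(=O)C(C)(C)C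
F5 | step 4 | 4-[(3S)-3-hydroxy-6-(trimethylsilyl)hex-5-yn-1-yl]-2-methoxyphenyl pivalate | COc1cc(CC[C@H](O)CC#C[Si](C)(C)C)ccc1OC(=O)C(C)(C)C
F6 | step 8 | 2-methoxy-4-[(3S)-3-(trimethylsilyloxy)hex-5-yn-1-yl]phenyl pivalate | COc1cc(CC[C@H](O[Si](C)(C)C)CC#C)ccc1OC(=O)C(C)(C)C
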